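## Retrosynthetic overview

- The cyclohexanone ring is the only ring made, and it is closed last, by intramolecular Friedel–Crafts acylation (C1–C8a) of a 4,4-diarylbutanoic acid; both aromatic ring systems are bought.
- The acid chain comes from a propenyl group by cross-metathesis with benzyl acrylate, then one hydrogenation that also removes all benzyl groups.
- The stereocentre and the C4–C4a bond are made together by an aromatic Claisen rearrangement of an (S,E)-allyl aryl ether, with 1,3-chirality transfer from C–O to C–C.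
- That ether comes from hydroboration/Suzuki coupling of an (S)-aryl 1-methylpropargyl ether with a 4-bromo-1-naphthyl benzyl ether.
- The propargyl ether is made by Mitsunobu inversion of (R)-but-3-yn-2-ol with 4-(benzyloxy)phenol; the bromide by para-bromination and benzylation of 5-methoxy-1-naphthol.

Assumption: 5-methoxynaphthalen-1-ol and (R)-but-3-yn-2-ol (≥98% ee) are taken as catalogue compounds; the stereocentre of the target, read from the SMILES, is (S).

## Route

Step 1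
Reactants: 1 5-methoxynaphthalen-1-ol
Product: 2 4-bromo-5-methoxynaphthalen-1-ol
Conditions: NBS (1.0 equiv), MeCN, −20 → 0 °C, dark
Reagents that add atoms: N-bromosuccinimide, O=C1CCC(=O)N1Br
Why: Electrophilic aromatic bromination goes para to the free OH (the more activated ring; NBS/MeCN is para-selective), i.e. at C4 peri to OMe, and one equivalent at low temperature limits 2-bromination and oxidation to the quinone.

Step 2
Reactants: 2 4-bromo-5-methoxynaphthalen-1-ol
Product: 3 1-(benzyloxy)-4-bromo-5-methoxynaphthalene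
Conditions: BnBr, K2CO3, DMF, rt
Reagents that add atoms: benzyl bromide, BrCc1ccccc1
Why: Williamson ether synthesis; the benzyl ether masks the naphthol through the Pd, thermal and Ru steps and is later removed by hydrogenolysis without touching the methyl ether.

Step 3
Reactants: 4 (R)-but-3-yn-2-ol; 5 4-(benzyloxy)phenol
Product: 6 (S)-1-(benzyloxy)-4-(but-3-yn-2-yloxy)benzene
Conditions: PPh3, DIAD, THF, 0 °C → rt
Reagents that add atoms: none
Why: Mitsunobu reaction; SN2 displacement of the oxyphosphonium by the phenol inverts the carbinol, (R)-alcohol → (S)-ether, and secondary propargylic alcohols do this without SN1 or SN2′ leakage.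

Step 4
Reactants: 6 (S)-1-(benzyloxy)-4-(but-3-yn-2-yloxy)benzene; 3 1-(benzyloxy)-4-bromo-5-methoxynaphthalene
Product: 8 1-(benzyloxy)-4-{(1E,3S)-3-[4-(benzyloxy)phenoxy]but-1-en-1-yl}-5-methoxynaphthalene, via (S,E)-2-{3-[4-(benzyloxy)phenoxy]but-1-en-1-yl}-4,4,5,5-tetramethyl-1,3,2-dioxaborolane 7 (not isolated)
Conditions: HBpin (1.1 equiv), Cp2Zr(H)Cl (5 mol%), CH2Cl2, rt; then 3, Pd(dppf)Cl2 (3 mol%), aq. K3PO4, THF, 45 °C
Reagents that add atoms: none
Why: Zr-catalysed syn, anti-Markovnikov hydroboration gives the (E)-alkenylboronate, and Suzuki–Miyaura coupling joins it to 3 with retention of alkene geometry; the C–O stereocentre is not involved, and the mild temperature limits Pd(0) ionisation of the allylic aryl ether.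

Step 5
Reactants: 8 1-(benzyloxy)-4-{(1E,3S)-3-[4-(benzyloxy)phenoxy]but-1-en-1-yl}-5-methoxynaphthalene
Product: 10 4-(benzyloxy)-2-[(1S,2E)-1-(4-(benzyloxy)-8-methoxynaphthalen-1-yl)but-2-en-1-yl]phenol, via (6R)-4-(benzyloxy)-6-[(1R,2E)-1-(4-(benzyloxy)-8-methoxynaphthalen-1-yl)but-2-en-1-yl]cyclohexa-2,4-dien-1-one 9 (not isolated)
Conditions: PhNEt2 (degassed), 150 °C, sealed tube, Ar
Reagents that add atoms: none
Why: Aromatic Claisen rearrangement ([3,3]-sigmatropic) through a chair transition state with the methyl group equatorial and the E-alkene delivers the ortho carbon to the face from which the C–O bond departs, so the (S) C–O centre becomes the (S) diarylmethine with an E-propenyl group, and dienone 9 tautomerises to the phenol.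

Step 6
Reactants: 10 4-(benzyloxy)-2-[(1S,2E)-1-(4-(benzyloxy)-8-methoxynaphthalen-1-yl)but-2-en-1-yl]phenol; 11 benzyl acrylate
Product: 12 benzyl (2E,4S)-4-[5-(benzyloxy)-2-hydroxyphenyl]-4-[4-(benzyloxy)-8-methoxynaphthalen-1-yl]but-2-enoate
Conditions: 11 (5 equiv), Hoveyda–Grubbs II (5 mol%), 1,4-benzoquinone (10 mol%), CH2Cl2, 40 °C; neutral work-up
Reagents that add atoms: none
Why: Olefin cross-metathesis exchanges the ethylidene end of the propenyl group (lost as propene) for the acrylate to give the E-enoate without touching the sp3 stereocentre; benzoquinone suppresses Ru–H double-bond migration and neutral handling avoids oxa-Michael closure by the ortho phenol.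

Step 7
Reactants: 12 benzyl (2E,4S)-4-[5-(benzyloxy)-2-hydroxyphenyl]-4-[4-(benzyloxy)-8-methoxynaphthalen-1-yl]but-2-enoate
Product: 13 (4S)-4-(2,5-dihydroxyphenyl)-4-(4-hydroxy-8-methoxynaphthalen-1-yl)butanoic acid
Conditions: H2 (1 atm), 10% Pd/C, EtOAc–MeOH, rt
Reagents that add atoms: none
Why: Heterogeneous hydrogenation saturates the enoate and hydrogenolyses the benzyl ester and both benzyl ethers in one operation, while the methyl ether, the naphthalene and the diarylmethine C–H are inert.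

Step 8
Reactants: 13 (4S)-4-(2,5-dihydroxyphenyl)-4-(4-hydroxy-8-methoxynaphthalen-1-yl)butanoic acid
Product: 14 (4S)-5,8-dihydroxy-4-(4-hydroxy-8-methoxynaphthalen-1-yl)-3,4-dihydronaphthalen-1(2H)-one
Conditions: Eaton's reagent (P2O5 in MeSO3H), rt, Ar; ice-water quench
Reagents that add atoms: none
Why: Intramolecular Friedel–Crafts acylation closes the six-membered ring onto the hydroquinone carbon ortho to OH (more activated than naphthalene C2, and any aryl ester formed first re-ionises in this medium), giving the hydrogen-bonded hydroxy ketone with the stereocentre untouched.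

## Compound list

1 | 5-methoxynaphthalen-1-ol | COc1cccc2c(O)cccc12 | starting material
2 | 4-bromo-5-methoxynaphthalen-1-ol | COc1cccc2c(O)ccc(Br)c12 | intermediate
3 | 1-(benzyloxy)-4-bromo-5-methoxynaphthalene | COc1cccc2c(OCc3ccccc3)ccc(Br)c12 | intermediate
4 | (R)-but-3-yn-2-ol | C[C@@H](O)C#C | starting material
5 | 4-(benzyloxy)phenol | Oc1ccc(OCc2ccccc2)cc1 | starting material
6 | (S)-1-(benzyloxy)-4-(but-3-yn-2-yloxy)benzene | C[C@H](Oc1ccc(OCc2ccccc2)cc1)C#C | intermediate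
7 | (S,E)-2-{3-[4-(benzyloxy)phenoxy]but-1-en-1-yl}-4,4,5,5-tetramethyl-1,3,2-dioxaborolane | C[C@H](Oc1ccc(OCc2ccccc2)cc1)/C=C/B1OC(C)(C)C(C)(C)O1 | intermediate
8 | 1-(benzyloxy)-4-{(1E,3S)-3-[4-(benzyloxy)phenoxy]but-1-en-1-yl}-5-methoxynaphthalene | C[C@H](Oc1ccc(OCc2ccccc2)cc1)/C=C/c1ccc(OCc2ccccc2)c2cccc(OC)c12 | intermediate
9 | (6R)-4-(benzyloxy)-6-[(1R,2E)-1-(4-(benzyloxy)-8-methoxynaphthalen-1-yl)but-2-en-1-yl]cyclohexa-2,4-dien-1-one | C/C=C/[C@H]([C@@H]1C=C(OCc2ccccc2)C=CC1=O)c1ccc(OCc2ccccc2)c2cccc(OC)c12 | intermediate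
10 | 4-(benzyloxy)-2-[(1S,2E)-1-(4-(benzyloxy)-8-methoxynaphthalen-1-yl)but-2-en-1-yl]phenol | C/C=C/[C@H](c1cc(OCc2ccccc2)ccc1O)c1ccc(OCc2ccccc2)c2cccc(OC)c12 | intermediate
11 | benzyl acrylate | C=CC(=O)OCc1ccccc1 | starting material
12 | benzyl (2E,4S)-4-[5-(benzyloxy)-2-hydroxyphenyl]-4-[4-(benzyloxy)-8-methoxynaphthalen-1-yl]but-2-enoate | O=C(OCc1ccccc1)/C=C/[C@H](c1cc(OCc2ccccc2)ccc1O)c1ccc(OCc2ccccc2)c2cccc(OC)c12 | intermediate
13 | (4S)-4-(2,5-dihydroxyphenyl)-4-(4-hydroxy-8-methoxynaphthalen-1-yl)butanoic acid | OC(=O)CC[C@H](c1cc(O)ccc1O)c1ccc(O)c2cccc(OC)c12 | intermediate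
14 | (4S)-5,8-dihydroxy-4-(4-hydroxy-8-methoxynaphthalen-1-yl)-3,4-dihydronaphthalen-1(2H)-one | COc1cccc2c(O)ccc([C@@H]3CCC(=O)c4c(O)ccc(O)c43)c12 | target

## Step count and risks

Total steps: 8. Longest linear sequence: 7 (1 → 2 → 3 → 8 → 10 → 12 → 13 → 14).

Steps most likely to fail:

**Step 5 (Claisen rearrangement).** The C–O bond of 8 is secondary, allylic and conjugated to a 4-alkoxynaphthyl group, so heating may cause ionisation (loss of ee, [1,3]-shifted products) or elimination to the naphthylbutadiene and 5. A minor axial-methyl chair would also give the Z-alkene with the opposite configuration. The fallback removes the donor that stabilises the allyl cation. It sets out from 2 (with 6). Compound 2 is acylated with pivaloyl chloride (Et3N, DMAP, CH2Cl2) to 4-bromo-5-methoxynaphthalen-1-yl pivalate F1. Hydroboration of 6 and Suzuki coupling with F1 under the step 4 conditions gives 4-{(1E,3S)-3-[4-(benzyloxy)phenoxy]but-1-en-1-yl}-5-methoxynaphthalen-1-yl pivalate F2. Its Claisen rearrangement (PhNEt2, 160 °C) gives 4-{(1S,2E)-1-[5-(benzyloxy)-2-hydroxyphenyl]but-2-en-1-yl}-5-methoxynaphthalen-1-yl pivalate F3. Cross-metathesis with 11 gives benzyl (2E,4S)-4-[5-(benzyloxy)-2-hydroxyphenyl]-4-[8-methoxy-4-(pivaloyloxy)naphthalen-1-yl]but-2-enoate F4. H2, Pd/C gives (4S)-4-(2,5-dihydroxyphenyl)-4-[8-methoxy-4-(pivaloyloxy)naphthalen-1-yl]butanoic acid F5. LiOH in degassed THF–H2O, then acid, removes the pivalate and the route is rejoined at 13.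

**Step 6 (cross-metathesis).** The internal olefin next to a diarylmethine is hindered and may react slowly or isomerise. The fallback makes the metathesis intramolecular and sets out from 10. The phenol is esterified with acryloyl chloride (Et3N, CH2Cl2, −20 °C) to 4-(benzyloxy)-2-[(1S,2E)-1-(4-(benzyloxy)-8-methoxynaphthalen-1-yl)but-2-en-1-yl]phenyl acrylate F6. Ring-closing metathesis (Grubbs II, toluene, 80 °C, high dilution) gives (5S)-7-(benzyloxy)-5-[4-(benzyloxy)-8-methoxynaphthalen-1-yl]-1-benzoxepin-2(5H)-one F7. H2, Pd/C gives (5S)-7-hydroxy-5-(4-hydroxy-8-methoxynaphthalen-1-yl)-4,5-dihydro-1-benzoxepin-2(3H)-one F8. The lactone is opened with LiOH (degassed THF–H2O, then acid) and the route is rejoined at 13.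

**Step 8 (Friedel–Crafts closure on the free triphenol).** Strong acid may give acylation at naphthalene C2, oligomers, or acid-induced dealkylation at the diarylmethine with loss of ee. The fallback closes the ring before deprotection under mild, anhydride-activated conditions and sets out from 10. The phenol is benzylated (BnBr, K2CO3, DMF) to 1-(benzyloxy)-4-{(1S,2E)-1-[2,5-bis(benzyloxy)phenyl]but-2-en-1-yl}-5-methoxynaphthalene F9. Cross-metathesis with 11 gives benzyl (2E,4S)-4-[2,5-bis(benzyloxy)phenyl]-4-[4-(benzyloxy)-8-methoxynaphthalen-1-yl]but-2-enoate F10. H2 over ethylenediamine-poisoned Pd/C in THF reduces the alkene and cleaves only the benzyl ester, giving (4S)-4-[2,5-bis(benzyloxy)phenyl]-4-[4-(benzyloxy)-8-methoxynaphthalen-1-yl]butanoic acid F11. TFAA in CH2Cl2 at 0 °C forms the mixed anhydride (4S)-4-[2,5-bis(benzyloxy)phenyl]-4-[4-(benzyloxy)-8-methoxynaphthalen-1-yl]butanoic trifluoroacetic anhydride F12, not isolated, which cyclises onto the dialkoxybenzene ring to (4S)-5,8-bis(benzyloxy)-4-[4-(benzyloxy)-8-methoxynaphthalen-1-yl]-3,4-dihydronaphthalen-1(2H)-one F13. H2, Pd/C, EtOAc then rejoins the route at 14.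

## Further compounds

F1 | step 5 | 4-bromo-5-methoxynaphthalen-1-yl pivalate | COc1cccc2c(OC(=O)C(C)(C)C)ccc(Br)c12
F2 | step 5 | 4-{(1E,3S)-3-[4-(benzyloxy)phenoxy]but-1-en-1-yl}-5-methoxynaphthalen-1-yl pivalate | C[C@H](Oc1ccc(OCc2ccccc2)cc1)/C=C/c1ccc(OC(=O)C(C)(C)C)c2cccc(OC)c12
F3 | step 5 | 4-{(1S,2E)-1-[5-(benzyloxy)-2-hydroxyphenyl]but-2-en-1-yl}-5-methoxynaphthalen-1-yl pivalate | C/C=C/[C@H](c1cc(OCc2ccccc2)ccc1O)c1ccc(OC(=O)C(C)(C)C)c2cccc(OC)c12
F4 | step 5 | benzyl (2E,4S)-4-[5-(benzyloxy)-2-hydroxyphenyl]-4-[8-methoxy-4-(pivaloyloxy)naphthalen-1-yl]but-2-enoate | O=C(OCc1ccccc1)/C=C/[C@H](c1cc(OCc2ccccc2)ccc1O)c1ccc(OC(=O)C(C)(C)C)c2cccc(OC)c12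
F5 | step 5 | (4S)-4-(2,5-dihydroxyphenyl)-4-[8-methoxy-4-(pivaloyloxy)naphthalen-1-yl]butanoic acid | OC(=O)CC[C@H](c1cc(O)ccc1O)c1ccc(OC(=O)C(C)(C)C)c2cccc(OC)c12
F6 | step 6 | 4-(benzyloxy)-2-[(1S,2E)-1-(4-(benzyloxy)-8-methoxynaphthalen-1-yl)but-2-en-1-yl]phenyl acrylate | C/C=C/[C@H](c1cc(OCc2ccccc2)ccc1OC(=O)C=C)c1ccc(OCc2ccccc2)c2cccc(OC)c12
F7 | step 6 | (5S)-7-(benzyloxy)-5-[4-(benzyloxy)-8-methoxynaphthalen-1-yl]-1-benzoxepin-2(5H)-one | O=C1C=C[C@@H](c2ccc(OCc3ccccc3)c3cccc(OC)c23)c2cc(OCc3ccccc3)ccc2O1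
F8 | step 6 | (5S)-7-hydroxy-5-(4-hydroxy-8-methoxynaphthalen-1-yl)-4,5-dihydro-1-benzoxepin-2(3H)-one | O=C1CC[C@@H](c2ccc(O)c3cccc(OC)c23)c2cc(O)ccc2O1
F9 | step 8 | 1-(benzyloxy)-4-{(1S,2E)-1-[2,5-bis(benzyloxy)phenyl]but-2-en-1-yl}-5-methoxynaphthalene | C/C=C/[C@H](c1cc(OCc2ccccc2)ccc1OCc1ccccc1)c1ccc(OCc2ccccc2)c2cccc(OC)c12
F10 | step 8 | benzyl (2E,4S)-4-[2,5-bis(benzyloxy)phenyl]-4-[4-(benzyloxy)-8-methoxynaphthalen-1-yl]but-2-enoate | O=C(OCc1ccccc1)/C=C/[C@H](c1cc(OCc2ccccc2)ccc1OCc1ccccc1)c1ccc(OCc2ccccc2)c2cccc(OC)c12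
F11 | step 8 | (4S)-4-[2,5-bis(benzyloxy)phenyl]-4-[4-(benzyloxy)-8-methoxynaphthalen-1-yl]butanoic acid | OC(=O)CC[C@H](c1cc(OCc2ccccc2)ccc1OCc1ccccc1)c1ccc(OCc2ccccc2)c2cccc(OC)c12
F12 | step 8 | (4S)-4-[2,5-bis(benzyloxy)phenyl]-4-[4-(benzyloxy)-8-methoxynaphthalen-1-yl]butanoic trifluoroacetic anhydride | FC(F)(F)C(=O)OC(=O)CC[C@H](c1cc(OCc2ccccc2)ccc1OCc1ccccc1)c1ccc(OCc2ccccc2)c2cccc(OC)c12
F13 | step 8 | (4S)-5,8-bis(benzyloxy)-4-[4-(benzyloxy)-8-methoxynaphthalen-1-yl]-3,4-dihydronaphthalen-1(2H)-one | COc1cccc2c(OCc3ccccc3)ccc([C@@H]3CCC(=O)c4c(OCc5ccccc5)ccc(OCc5ccccc5)c43)c12
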